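**Plan**

1. Retrosynthesis: the 7‑O‑MOM group is removed last. Before it, one retro‑operation opens ring C at O1–C2 (back to a trans‑epoxide across C2–C3) and returns both C‑prenyl bonds (C8–CH2 on ring A, C3'–CH2 on ring B) to the neighbouring oxygens O1 and O4' as 2‑methylbut‑3‑en‑2‑yl ethers. The epoxide then goes back to a chalcone alkene, and that alkene to an acetophenone plus a benzaldehyde.
2. Enabling feature: C8 is ortho to O1 and is its only free ortho carbon (the other, C4a, carries C4), and C3' is ortho to O4'. Each prenyl group is therefore the [3,3] image of a tertiary allyl ether on the adjacent oxygen, and the shift on ring A frees O1 where it can reach the benzylic, para‑oxygenated epoxide carbon (future C2).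
3. Forward: rings A and B are bought (2,4‑dihydroxyacetophenone, 4‑hydroxybenzaldehyde), etherified (propargylation, semihydrogenation), joined by Claisen–Schmidt condensation and epoxidised. One thermal operation then installs both prenyl groups and closes ring C, the only ring made; MOM removal ends the route.
4. Stereochemistry: Julia–Colonna epoxidation sets the (2R,3S)‑epoxide. C3 (R) is its untouched alpha carbon; C2 (R) results from inversion at the beta carbon during ring closure (2,3‑trans).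

Key step: step 8

Assumption: poly‑L‑leucine is taken to give the (alpha‑R, beta‑S) epoxide with this ortho‑alkoxylated chalcone as it does with simple chalcones; poly‑D‑leucine would be used should the sense be reversed.

**Route**

Step 1
Reactants: 1 2,4‑dihydroxyacetophenone
Product: 2 1‑[2‑hydroxy‑4‑(methoxymethoxy)phenyl]ethanone
Conditions: MOMCl, K2CO3, acetone, 0 °C to rt
Reagents that add atoms: chloromethyl methyl ether (MOMCl), COCCl
Why: Williamson etherification; the 2‑OH is tied up in a hydrogen bond to the acetyl carbonyl, so the more acidic and freer 4‑OH should react alone.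

Step 2
Reactants: 2 1‑[2‑hydroxy‑4‑(methoxymethoxy)phenyl]ethanone, 3 3‑chloro‑3‑methylbut‑1‑yne
Product: 4 1‑[4‑(methoxymethoxy)‑2‑(2‑methylbut‑3‑yn‑2‑yloxy)phenyl]ethanone
Conditions: K2CO3, KI, CuI (cat.), DMF, 60 °C
Reagents that add atoms: none
Why: Copper‑catalysed propargylic substitution of the tertiary chloride by the phenoxide (copper acetylide, then an allenylidene‑type electrophile attacked at the tertiary carbon), the standard route to aryl 1,1‑dimethylpropargyl ethers; the ether is made at the alkyne stage because it does not rearrange at this temperature.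

Step 3
Reactants: 4 1‑[4‑(methoxymethoxy)‑2‑(2‑methylbut‑3‑yn‑2‑yloxy)phenyl]ethanone
Product: 5 1‑[4‑(methoxymethoxy)‑2‑(2‑methylbut‑3‑en‑2‑yloxy)phenyl]ethanone
Conditions: H2 (1 atm), Pd/CaCO3 poisoned with Pb(OAc)2, quinoline, EtOAc, rt
Reagents that add atoms: none
Why: Lindlar semihydrogenation: the poisoned palladium surface reduces the terminal alkyne to the vinyl group and should stop there, leaving ketone and acetal untouched.

Step 4
Reactants: 6 4‑hydroxybenzaldehyde, 3 3‑chloro‑3‑methylbut‑1‑yne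
Product: 7 4‑(2‑methylbut‑3‑yn‑2‑yloxy)benzaldehyde
Conditions: K2CO3, KI, CuI (cat.), acetone, reflux
Reagents that add atoms: none
Why: The same copper‑catalysed propargylic etherification, here on an unhindered, acidic phenol.

Step 5
Reactants: 7 4‑(2‑methylbut‑3‑yn‑2‑yloxy)benzaldehyde
Product: 8 4‑(2‑methylbut‑3‑en‑2‑yloxy)benzaldehyde
Conditions: H2 (1 atm), Pd/CaCO3 poisoned with Pb(OAc)2, quinoline, EtOAc, rt
Reagents that add atoms: none
Why: Lindlar semihydrogenation; the aldehyde is not reduced under these conditions.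

Step 6
Reactants: 5 1‑[4‑(methoxymethoxy)‑2‑(2‑methylbut‑3‑en‑2‑yloxy)phenyl]ethanone, 8 4‑(2‑methylbut‑3‑en‑2‑yloxy)benzaldehyde
Product: 9 (E)‑1‑[4‑(methoxymethoxy)‑2‑(2‑methylbut‑3‑en‑2‑yloxy)phenyl]‑3‑[4‑(2‑methylbut‑3‑en‑2‑yloxy)phenyl]prop‑2‑en‑1‑one
Conditions: KOH, EtOH, rt
Reagents that add atoms: none
Why: Claisen–Schmidt aldol condensation: the methyl ketone enolate adds to the non‑enolisable aldehyde and E1cB loss of water gives the (E)‑enone; room temperature keeps both tertiary allyl ethers from rearranging early.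

Step 7
Reactants: 9 (E)‑1‑[4‑(methoxymethoxy)‑2‑(2‑methylbut‑3‑en‑2‑yloxy)phenyl]‑3‑[4‑(2‑methylbut‑3‑en‑2‑yloxy)phenyl]prop‑2‑en‑1‑one
Product: 10 [4‑(methoxymethoxy)‑2‑(2‑methylbut‑3‑en‑2‑yloxy)phenyl]{(2R,3S)‑3‑[4‑(2‑methylbut‑3‑en‑2‑yloxy)phenyl]oxiran‑2‑yl}methanone
Conditions: poly‑L‑leucine (immobilised), urea–H2O2, DBU, THF, rt
Reagents that add atoms: hydrogen peroxide (used as its urea adduct), OO
Why: Julia–Colonna epoxidation (Weitz–Scheffer type): hydroperoxide adds to the enone bound at the N‑terminus of the poly‑L‑leucine helix and the enolate closes to the trans‑epoxide, the helix choosing the enone face and thereby both centres (2R,3S); the isolated vinyl groups are inert to the nucleophilic oxidant.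

Step 8
Reactants: 10 [4‑(methoxymethoxy)‑2‑(2‑methylbut‑3‑en‑2‑yloxy)phenyl]{(2R,3S)‑3‑[4‑(2‑methylbut‑3‑en‑2‑yloxy)phenyl]oxiran‑2‑yl}methanone
Product: 12 (2R,3R)‑3‑hydroxy‑2‑[4‑hydroxy‑3‑(3‑methylbut‑2‑enyl)phenyl]‑7‑(methoxymethoxy)‑8‑(3‑methylbut‑2‑enyl)‑2,3‑dihydrochromen‑4‑one, via diprenyl bisphenol epoxy ketone 11 (not isolated)
Conditions: PhNEt2 (degassed), 125 °C, Ar
Reagents that add atoms: none
Why: Proposed new method: two aromatic Claisen [3,3] shifts (chair‑like, then enolisation) turn the aryl 2‑methylbut‑3‑en‑2‑yl ethers into ortho‑prenyl phenols, on ring A necessarily at the future C8 because the other ortho carbon carries the acyl group and on ring B at either of two equivalent ortho carbons, and the phenol so released on ring A (future O1), held beside the oxirane by its hydrogen bond to the ketone, opens the epoxide at the benzylic carbon. The closest known reaction types are the thermal Claisen rearrangement of aryl 1,1‑dimethylallyl ethers to ortho‑prenyl phenols and the cyclisation of 2'‑hydroxychalcone epoxides to trans‑dihydroflavonols; new is only their coupling, with the rearrangement itself unmasking the nucleophile in the presence of the epoxide. Ring C closes by 6‑endo‑tet attack of O1 on the epoxide carbon that becomes C2. C3 keeps the configuration of the epoxide alpha carbon, whose C–O bond is not touched, and C2 is set by inversion at the beta carbon, the resulting 2,3‑trans (diequatorial) arrangement also being the thermodynamic one should the opening become loose or quinone‑methide‑like once ring B carries its free para‑hydroxyl. The step needs beta (6‑endo) over alpha (5‑exo, aurone‑type) opening, secured by the para‑oxygenated benzylic beta carbon and the absence of a substituent at the other ortho position of the ketone, and it needs concerted [3,3] shift over ionisation of the tertiary ethers, secured by the weakly basic, non‑nucleophilic amine solvent, which also keeps the new ortho‑prenyl phenols from closing to chromans.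

Step 9
Reactants: 12 (2R,3R)‑3‑hydroxy‑2‑[4‑hydroxy‑3‑(3‑methylbut‑2‑enyl)phenyl]‑7‑(methoxymethoxy)‑8‑(3‑methylbut‑2‑enyl)‑2,3‑dihydrochromen‑4‑one
Product: 13 3‑hydroxyglabrol, (2R,3R)‑3,7‑dihydroxy‑2‑[4‑hydroxy‑3‑(3‑methylbut‑2‑enyl)phenyl]‑8‑(3‑methylbut‑2‑enyl)‑2,3‑dihydrochromen‑4‑one
Conditions: HCl (3 M aq), MeOH, 40 °C
Reagents that add atoms: none
Why: Acid‑catalysed transacetalisation of the aryl MOM ether to methanol; dilute acid and mild temperature should leave the ortho‑prenyl phenols uncyclised and the two stereocentres untouched.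

**Compound list**

1 | 2,4‑dihydroxyacetophenone | CC(=O)c1ccc(O)cc1O | starting material
2 | 1‑[2‑hydroxy‑4‑(methoxymethoxy)phenyl]ethanone | CC(=O)c1ccc(OCOC)cc1O | intermediate
3 | 3‑chloro‑3‑methylbut‑1‑yne | C#CC(C)(C)Cl | starting material
4 | 1‑[4‑(methoxymethoxy)‑2‑(2‑methylbut‑3‑yn‑2‑yloxy)phenyl]ethanone | CC(=O)c1ccc(OCOC)cc1OC(C)(C)C#C | intermediate
5 | 1‑[4‑(methoxymethoxy)‑2‑(2‑methylbut‑3‑en‑2‑yloxy)phenyl]ethanone | CC(=O)c1ccc(OCOC)cc1OC(C)(C)C=C | intermediate
6 | 4‑hydroxybenzaldehyde | O=Cc1ccc(O)cc1 | starting material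
7 | 4‑(2‑methylbut‑3‑yn‑2‑yloxy)benzaldehyde | O=Cc1ccc(OC(C)(C)C#C)cc1 | intermediate
8 | 4‑(2‑methylbut‑3‑en‑2‑yloxy)benzaldehyde | O=Cc1ccc(OC(C)(C)C=C)cc1 | intermediate
9 | (E)‑1‑[4‑(methoxymethoxy)‑2‑(2‑methylbut‑3‑en‑2‑yloxy)phenyl]‑3‑[4‑(2‑methylbut‑3‑en‑2‑yloxy)phenyl]prop‑2‑en‑1‑one | C=CC(C)(C)Oc1ccc(/C=C/C(=O)c2ccc(OCOC)cc2OC(C)(C)C=C)cc1 | intermediate
10 | [4‑(methoxymethoxy)‑2‑(2‑methylbut‑3‑en‑2‑yloxy)phenyl]{(2R,3S)‑3‑[4‑(2‑methylbut‑3‑en‑2‑yloxy)phenyl]oxiran‑2‑yl}methanone | COCOc1ccc(C(=O)[C@@H]2O[C@H]2c2ccc(OC(C)(C)C=C)cc2)c(OC(C)(C)C=C)c1 | intermediate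
11 | [2‑hydroxy‑4‑(methoxymethoxy)‑3‑(3‑methylbut‑2‑enyl)phenyl]{(2R,3S)‑3‑[4‑hydroxy‑3‑(3‑methylbut‑2‑enyl)phenyl]oxiran‑2‑yl}methanone (diprenyl bisphenol epoxy ketone, not isolated) | COCOc1ccc(C(=O)[C@@H]2O[C@H]2c2ccc(O)c(CC=C(C)C)c2)c(O)c1CC=C(C)C | intermediate
12 | (2R,3R)‑3‑hydroxy‑2‑[4‑hydroxy‑3‑(3‑methylbut‑2‑enyl)phenyl]‑7‑(methoxymethoxy)‑8‑(3‑methylbut‑2‑enyl)‑2,3‑dihydrochromen‑4‑one | CC(C)=CCc1cc([C@H]2Oc3c(ccc(OCOC)c3CC=C(C)C)C(=O)[C@@H]2O)ccc1O | intermediate
13 | 3‑hydroxyglabrol, (2R,3R)‑3,7‑dihydroxy‑2‑[4‑hydroxy‑3‑(3‑methylbut‑2‑enyl)phenyl]‑8‑(3‑methylbut‑2‑enyl)‑2,3‑dihydrochromen‑4‑one | CC(C)=CCc1cc([C@H]2Oc3c(ccc(O)c3CC=C(C)C)C(=O)[C@@H]2O)ccc1O | target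

**Count and risks**

Total steps: 9. Longest linear sequence: 7 (steps 1, 2, 3, 6, 7, 8, 9).

Step 8 (proposed new method). What may go wrong: the epoxide may open or rearrange (acyl shift, quinone‑methide formation once ring B is a free para‑phenol) before ring A has released its phenol, or the tertiary ethers may lose isoprene instead of rearranging. The fallback uses known chemistry and sets out from chalcone 9, whose enone tolerates the rearrangement temperature. Heating 9 in PhNEt2 at 130 °C should give, by the same double Claisen rearrangement, (E)‑1‑[2‑hydroxy‑4‑(methoxymethoxy)‑3‑(3‑methylbut‑2‑enyl)phenyl]‑3‑[4‑hydroxy‑3‑(3‑methylbut‑2‑enyl)phenyl]prop‑2‑en‑1‑one F1. Both phenols are then capped (MOMCl, NaH, DMF, 0 °C) to give the tris‑MOM chalcone F2. Julia–Colonna epoxidation as in step 7 should give the (2R,3S)‑epoxide F3. HCl in MeOH then removes the three MOM groups, with closure of the freed 2'‑OH onto the benzylic epoxide carbon (the established deprotection–cyclisation of 2'‑O‑MOM chalcone epoxides). This comes back to the route at the target 13.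

Step 7. What may go wrong: poor facial selectivity or slow hydroperoxide addition, because the ortho tert‑alkoxy group twists the aryl ketone out of the conformation the helical catalyst recognises. The fallback sets out from 9. Luche reduction (NaBH4, CeCl3·7H2O, MeOH, 0 °C) should give the racemic (E)‑allylic alcohol F4. Sharpless kinetic‑resolution epoxidation (Ti(OiPr)4, L‑(+)‑diisopropyl tartrate, t‑BuOOH, 4 Å sieves, CH2Cl2, −20 °C, about half conversion) should give the anti (erythro) epoxy alcohol F5, the reagent choosing both the alkene face and the fast‑reacting carbinol enantiomer. Dess–Martin oxidation then comes back to the route at epoxide 10. Unreacted alcohol can be returned to 9 with MnO2.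

Step 2. What may go wrong: incomplete etherification of the hydrogen‑bonded, hindered phenoxide, or dehydrochlorination of the tertiary chloride outpacing substitution. The fallback sets out from 2 and replaces propargylation plus semihydrogenation by a Tsuji–Trost O‑allylation. tert‑Butyl 2‑methylbut‑3‑en‑2‑yl carbonate F6 (from 2‑methylbut‑3‑en‑2‑ol, n‑BuLi and Boc2O) and Pd(PPh3)4 in THF at 0 °C should form the tertiary ether directly, the phenoxide attacking the more substituted terminus of the 1,1‑dimethylallyl palladium intermediate. This comes back to the route at 5, bypassing 4 and step 3.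

**Further compounds**

F1 | step 8 | (E)‑1‑[2‑hydroxy‑4‑(methoxymethoxy)‑3‑(3‑methylbut‑2‑enyl)phenyl]‑3‑[4‑hydroxy‑3‑(3‑methylbut‑2‑enyl)phenyl]prop‑2‑en‑1‑one | COCOc1ccc(C(=O)/C=C/c2ccc(O)c(CC=C(C)C)c2)c(O)c1CC=C(C)C
F2 | step 8 | (E)‑1‑[2,4‑bis(methoxymethoxy)‑3‑(3‑methylbut‑2‑enyl)phenyl]‑3‑[4‑(methoxymethoxy)‑3‑(3‑methylbut‑2‑enyl)phenyl]prop‑2‑en‑1‑one | COCOc1ccc(C(=O)/C=C/c2ccc(OCOC)c(CC=C(C)C)c2)c(OCOC)c1CC=C(C)C
F3 | step 8 | [2,4‑bis(methoxymethoxy)‑3‑(3‑methylbut‑2‑enyl)phenyl]{(2R,3S)‑3‑[4‑(methoxymethoxy)‑3‑(3‑methylbut‑2‑enyl)phenyl]oxiran‑2‑yl}methanone | COCOc1ccc(C(=O)[C@@H]2O[C@H]2c2ccc(OCOC)c(CC=C(C)C)c2)c(OCOC)c1CC=C(C)C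
F4 | step 7 | rac‑(E)‑1‑[4‑(methoxymethoxy)‑2‑(2‑methylbut‑3‑en‑2‑yloxy)phenyl]‑3‑[4‑(2‑methylbut‑3‑en‑2‑yloxy)phenyl]prop‑2‑en‑1‑ol | COCOc1ccc(C(O)/C=C/c2ccc(OC(C)(C)C=C)cc2)c(OC(C)(C)C=C)c1
F5 | step 7 | (S)‑[4‑(methoxymethoxy)‑2‑(2‑methylbut‑3‑en‑2‑yloxy)phenyl]{(2S,3S)‑3‑[4‑(2‑methylbut‑3‑en‑2‑yloxy)phenyl]oxiran‑2‑yl}methanol | COCOc1ccc([C@H](O)[C@@H]2O[C@H]2c2ccc(OC(C)(C)C=C)cc2)c(OC(C)(C)C=C)c1
F6 | step 2 | tert‑butyl 2‑methylbut‑3‑en‑2‑yl carbonate | C=CC(C)(C)OC(=O)OC(C)(C)C
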